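**Retrosynthetic overview**

1. Numbering: C1 lactone C=O, C2–C6 ring CH2, C7 ring carbinol, C8/C9/C10 cyclopropane, C11 and C14 carbinols, C12=C13 (E), C16=C17 and C19=C20 (Z). Last cut is C11–C12: an (E)-alkenylzinc (C12–C22, O14 silylated) adds to a C11 aldehyde.
2. Eight-membered lactone: cut at C6–C7 and tied instead at C1–C4 as a cyclobutane, giving a trans-cyclopropyl aldehyde (C7–C11) and (S)-2-vinylcyclobutanone dimethyl ketal (C1–C6). Their union is a strain-driven 2-oxonia-Cope ring expansion that ends at the lactone oxidation level.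
3. Enabling feature: in the oxocane ring, C7–O7–C1 and C4–C5–C6 are two three-atom halves joined at C6–C7 and facing each other 1,4 across the ring (C1···C4). A temporary C4=C5 alkene plus a C1–C4 bond make them the six-atom array of a [3,3] shift. C2–C6 are unsubstituted, so the leftover alkene is removed by hydrogenation.
4. Building blocks: cyclobutane by catalytic asymmetric [2+2]; trans-cyclopropane by asymmetric Simmons–Smith reaction; C14 by asymmetric alkynylation of (3Z,6Z)-nona-3,6-dienal.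
5. Ring order: cyclobutane (step 1), cyclopropane (step 7), lactone ring (step 9, where the cyclobutane is consumed).

Key step: step 9

Assumption (remark on the chemistry): the face selection of the chiral catalysts in steps 1 and 14 is assigned by analogy with their usual behaviour; if either proves opposite, the equally available antipodal ligand is used and nothing else changes.

**Route**

Step 1
Reactants: 1 3-(prop-2-enoyl)-1,3-oxazolidin-2-one; 2 1,1-bis(methylsulfanyl)ethene
Product: 3 3-{[(1S)-2,2-bis(methylsulfanyl)cyclobutyl]carbonyl}-1,3-oxazolidin-2-one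
Conditions: TiCl2(OiPr)2 (10 mol %), (S,S)-TADDOL (11 mol %), 4 Å MS, toluene–petroleum ether, 0 °C
Reagents that add atoms: none
Why: TADDOL–titanium-catalysed stepwise [2+2] cycloaddition of an electron-rich ketene dithioacetal with the chelated acryloyl imide, in which the chiral titanium chelate shields one face of the acrylamide and so sets the ring stereocentre that becomes C4.

Step 2
Reactants: 3 3-{[(1S)-2,2-bis(methylsulfanyl)cyclobutyl]carbonyl}-1,3-oxazolidin-2-one
Product: 4 [(1S)-2,2-bis(methylsulfanyl)cyclobutyl]methanol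
Conditions: LiBH4, MeOH (1 equiv), THF, 0 °C → rt
Reagents that add atoms: none
Why: Reductive cleavage of an N-acyl oxazolidinone by LiBH4 should give the primary alcohol without touching the dithioketal or the stereocentre.

Step 3
Reactants: 4 [(1S)-2,2-bis(methylsulfanyl)cyclobutyl]methanol
Product: 5 [(1S)-2,2-dimethoxycyclobutyl]methanol
Conditions: PhI(OCOCF3)2 (1.2 equiv), 2,6-lutidine, dry MeOH, 3 Å MS, −10 °C → rt
Reagents that add atoms: methanol, CO
Why: Oxidative dethioketalisation with a bis(acyloxy)iodoarene in dry methanol should exchange both C–S bonds for C–OMe bonds through thionium ions that the solvent captures faster than they can lose the ring α-proton.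

Step 4
Reactants: 5 [(1S)-2,2-dimethoxycyclobutyl]methanol
Product: 6 (1S)-2,2-dimethoxycyclobutane-1-carbaldehyde
Conditions: Dess–Martin periodinane, pyridine, CH2Cl2, 0 °C → rt; used crude
Reagents that add atoms: none
Why: Dess–Martin oxidation under pyridine buffering is neutral enough to keep both the ketal and the α-stereocentre of the aldehyde.

Step 5
Reactants: 6 (1S)-2,2-dimethoxycyclobutane-1-carbaldehyde
Product: 7 (2S)-2-ethenyl-1,1-dimethoxycyclobutane
Conditions: Ph3PCH3Br, KN(SiMe3)2, THF, 0 °C; then 6, −78 → 0 °C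
Reagents that add atoms: methyltriphenylphosphonium bromide, C[P+](c1ccccc1)(c1ccccc1)c1ccccc1.[Br-]
Why: Wittig methylenation with the salt-poor non-stabilised ylide at low temperature should add to the aldehyde faster than it enolises it, so the stereocentre is carried into the vinyl ketal.

Step 6
Reactants: 8 (2E)-but-2-ene-1,4-diol
Product: 9 (2E)-4-{[tert-butyl(diphenyl)silyl]oxy}but-2-en-1-ol
Conditions: NaH (1.0 equiv), THF, 0 °C; TBDPSCl (1.0 equiv), 0 °C → rt
Reagents that add atoms: tert-butyl(chloro)diphenylsilane, CC(C)(C)[Si](Cl)(c1ccccc1)c1ccccc1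
Why: Monosilylation of a symmetric diol through its sparingly soluble mono-sodium alkoxide should favour the mono-ether.

Step 7
Reactants: 9 (2E)-4-{[tert-butyl(diphenyl)silyl]oxy}but-2-en-1-ol
Product: 10 [(1R,2R)-2-({[tert-butyl(diphenyl)silyl]oxy}methyl)cyclopropyl]methanol
Conditions: Et2Zn, CH2I2, DME, CH2Cl2, −10 °C; (4S,5S)-2-butyl-N,N,N′,N′-tetramethyl-1,3,2-dioxaborolane-4,5-dicarboxamide (1.2 equiv), −10 °C → rt; aq. NH4Cl, then aq. KOH wash
Reagents that add atoms: diiodomethane, ICI
Why: Asymmetric Simmons–Smith cyclopropanation (Charette dioxaborolane modification), in which the zinc alkoxide binds the chiral boronate and Zn(CH2I)2 delivers CH2 to one face of the E-alkene; the E geometry gives the trans ring and the (S,S)-ligand should give the (1R,2R)-product that carries C8 and C10.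

Step 8
Reactants: 10 [(1R,2R)-2-({[tert-butyl(diphenyl)silyl]oxy}methyl)cyclopropyl]methanol
Product: 11 (1R,2R)-2-({[tert-butyl(diphenyl)silyl]oxy}methyl)cyclopropane-1-carbaldehyde
Conditions: Dess–Martin periodinane, NaHCO3, CH2Cl2, 0 °C → rt
Reagents that add atoms: none
Why: Dess–Martin oxidation of a primary alcohol to the aldehyde; the cyclopropane α-carbon does not epimerise under these conditions.

Step 9
Reactants: 7 (2S)-2-ethenyl-1,1-dimethoxycyclobutane; 11 (1R,2R)-2-({[tert-butyl(diphenyl)silyl]oxy}methyl)cyclopropane-1-carbaldehyde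
Product: 14 (5Z,8R)-8-[(1R,2R)-2-({[tert-butyl(diphenyl)silyl]oxy}methyl)cyclopropyl]-3,4,7,8-tetrahydro-2H-oxocin-2-one, via oxocarbenium ion 12 (not isolated), via methyl lactonium ion 13 (not isolated)
Conditions: Me3SiOTf (30 mol %), 4 Å MS, CH2Cl2, −78 → −40 °C; Et3N quench
Reagents that add atoms: none
Why: Proposed new method: Me3SiOTf ionises ketal 7 to a 1-methoxycyclobutyl oxocarbenium ion, whose reversible capture by the carbonyl oxygen of 11 (as in transacetalisation) gives oxocarbenium ion 12 with O7 cis to the vinyl group; 12 is a 2-oxa-1,5-diene cation and should undergo a 2-oxonia-Cope ([3,3]) shift in which C6 bonds to C7 as the cyclobutane bond C1–C4 breaks, after which the O-methyl lactonium ion 13 is demethylated by MeOSiMe3 (giving Me2O and returning Me3SiOTf). The closest known reactions are the 2-oxonia-Cope shifts that accompany Prins cyclisations, the strain-driven Cope rearrangement of cis-1,2-divinylcyclobutane to cycloocta-1,5-diene and the ketene-acetal Claisen ring expansion to eight-membered lactones; what is new is a cyclobutanone ketal as the σ-bond donor, so that the shift ends directly at the lactone oxidation level. The eight-membered ring is therefore closed at C6–C7 by a sigmatropic four-atom ring expansion through a six-centre boat transition state and not by an end-to-end cyclisation, and it is made irreversible by release of cyclobutane strain and by passage from a mono-oxygenated to a dioxygenated cation. The only new stereocentre, C7, is set by chirality transfer from C4 of 7: a cis-1,2-disubstituted cyclobutane can react only through the boat, the (E)-oxocarbenium places cyclopropyl outside and H inside, and with (S)-C4 this geometry should deliver (R)-C7, while the C4=C5 alkene can only be Z in the ring. The step needs [3,3] to outrun Prins, ene and cation-rearrangement paths and needs C4 to keep its configuration; this is secured by intramolecularity, by the low nucleophilicity of a monosubstituted alkene towards other cations at −78 °C, and by using the ketal (no enolisable ketone, no added base) so that the allylic C4–H is not lost.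

Step 10
Reactants: 14 (5Z,8R)-8-[(1R,2R)-2-({[tert-butyl(diphenyl)silyl]oxy}methyl)cyclopropyl]-3,4,7,8-tetrahydro-2H-oxocin-2-one
Product: 15 (8R)-8-[(1R,2R)-2-({[tert-butyl(diphenyl)silyl]oxy}methyl)cyclopropyl]oxocan-2-one
Conditions: H2 (1 atm), RhCl(PPh3)3 (5 mol %), benzene–EtOH, rt
Reagents that add atoms: none
Why: Homogeneous hydrogenation with RhCl(PPh3)3 should saturate the only alkene (a cis-disubstituted ring alkene) and leave the cyclopropane, the lactone and the silyl ether untouched, with no stereocentre involved.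

Step 11
Reactants: 15 (8R)-8-[(1R,2R)-2-({[tert-butyl(diphenyl)silyl]oxy}methyl)cyclopropyl]oxocan-2-one
Product: 16 (8R)-8-[(1R,2R)-2-(hydroxymethyl)cyclopropyl]oxocan-2-one
Conditions: HF·pyridine, pyridine, THF, 0 °C → rt
Reagents that add atoms: none
Why: Fluoride-mediated cleavage of the silyl ether under buffered, weakly acidic conditions should spare the base-sensitive medium-ring lactone.

Step 12
Reactants: 16 (8R)-8-[(1R,2R)-2-(hydroxymethyl)cyclopropyl]oxocan-2-one
Product: 17 (1R,2R)-2-[(2R)-8-oxooxocan-2-yl]cyclopropane-1-carbaldehyde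
Conditions: Dess–Martin periodinane, NaHCO3, CH2Cl2, 0 °C
Reagents that add atoms: none
Why: Dess–Martin oxidation gives the C11 aldehyde without epimerising the cyclopropane carbon or opening the lactone.

Step 13
Reactants: 18 (3Z,6Z)-nona-3,6-dien-1-ol
Product: 19 (3Z,6Z)-nona-3,6-dienal
Conditions: Dess–Martin periodinane, NaHCO3, CH2Cl2, 0 °C; crude aldehyde used at once
Reagents that add atoms: none
Why: Buffered Dess–Martin oxidation is mild enough to keep the skipped (Z,Z)-diene from moving into conjugation with the new aldehyde.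

Step 14
Reactants: 19 (3Z,6Z)-nona-3,6-dienal; 20 ethynyl(trimethyl)silane
Product: 22 (3S,5Z,8Z)-1-(trimethylsilyl)undeca-5,8-dien-1-yn-3-ol, via alkynylzinc 21 (not isolated)
Conditions: 20, Et2Zn, HMPA, CH2Cl2, rt; (R)-BINOL (40 mol %), Ti(OiPr)4 (50 mol %); 19, 0 °C → rt; aq. NH4Cl
Reagents that add atoms: none
Why: BINOL–titanium-catalysed addition of an alkynylzinc to an aldehyde, in which the (R)-BINOL complex should direct the alkynyl group to the Re face and so set (S)-C14 under conditions that are neither strongly basic nor protic.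

Step 15
Reactants: 22 (3S,5Z,8Z)-1-(trimethylsilyl)undeca-5,8-dien-1-yn-3-ol
Product: 23 tert-butyl(dimethyl){[(3S,5Z,8Z)-1-(trimethylsilyl)undeca-5,8-dien-1-yn-3-yl]oxy}silane
Conditions: TBSCl, imidazole, DMF, rt
Reagents that add atoms: tert-butyl(chloro)dimethylsilane, CC(C)(C)[Si](C)(C)Cl
Why: Standard silylation of a secondary propargylic alcohol, which protects O14 through the organometallic coupling.

Step 16
Reactants: 23 tert-butyl(dimethyl){[(3S,5Z,8Z)-1-(trimethylsilyl)undeca-5,8-dien-1-yn-3-yl]oxy}silane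
Product: 24 tert-butyl(dimethyl){[(3S,5Z,8Z)-undeca-5,8-dien-1-yn-3-yl]oxy}silane
Conditions: K2CO3 (cat.), MeOH, 0 °C → rt
Reagents that add atoms: none
Why: Methanolysis cleaves the C(sp)–Si bond selectively, while the secondary silyl ether is stable to catalytic carbonate.

Step 17
Reactants: 24 tert-butyl(dimethyl){[(3S,5Z,8Z)-undeca-5,8-dien-1-yn-3-yl]oxy}silane; 17 (1R,2R)-2-[(2R)-8-oxooxocan-2-yl]cyclopropane-1-carbaldehyde
Product: 27 (8R)-8-[(1R,2R)-2-[(1S,2E,4S,6Z,9Z)-4-{[tert-butyl(dimethyl)silyl]oxy}-1-hydroxydodeca-2,6,9-trien-1-yl]cyclopropyl]oxocan-2-one, via alkenylborane 25 (not isolated), via alkenylzinc 26 (not isolated)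
Conditions: 24, Cy2BH, toluene, 0 °C → rt; Et2Zn, −78 °C; (−)-MIB (10 mol %); 17, −20 → 0 °C; aq. NH4Cl
Reagents that add atoms: none
Why: Syn hydroboration of the terminal alkyne (faster than of the Z-alkenes) fixes E-C12=C13, boron-to-zinc exchange gives the alkenylzinc, and its amino-alcohol-catalysed addition to the Si face of the aldehyde (catalyst control over the weak bias of the cyclopropane) should set (S)-C11 while the lactone stays inert to organozinc.

Step 18
Reactants: 27 (8R)-8-[(1R,2R)-2-[(1S,2E,4S,6Z,9Z)-4-{[tert-butyl(dimethyl)silyl]oxy}-1-hydroxydodeca-2,6,9-trien-1-yl]cyclopropyl]oxocan-2-one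
Product: 28 (8R)-8-[(1R,2R)-2-[(1S,2E,4S,6Z,9Z)-1,4-dihydroxydodeca-2,6,9-trien-1-yl]cyclopropyl]oxocan-2-one (CNP0227294.2)
Conditions: HF·pyridine, pyridine, THF, 0 °C → rt
Reagents that add atoms: none
Why: Buffered fluoride desilylation frees O14 without ionising the allylic alcohols, isomerising the skipped diene or opening the lactone.

**Compound list**

1 | 3-(prop-2-enoyl)-1,3-oxazolidin-2-one | C=CC(=O)N1CCOC1=O | starting material
2 | 1,1-bis(methylsulfanyl)ethene | C=C(SC)SC | starting material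
3 | 3-{[(1S)-2,2-bis(methylsulfanyl)cyclobutyl]carbonyl}-1,3-oxazolidin-2-one | O=C([C@@H]1CCC1(SC)SC)N1CCOC1=O | intermediate
4 | [(1S)-2,2-bis(methylsulfanyl)cyclobutyl]methanol | OC[C@@H]1CCC1(SC)SC | intermediate
5 | [(1S)-2,2-dimethoxycyclobutyl]methanol | OC[C@@H]1CCC1(OC)OC | intermediate
6 | (1S)-2,2-dimethoxycyclobutane-1-carbaldehyde | O=C[C@@H]1CCC1(OC)OC | intermediate
7 | (2S)-2-ethenyl-1,1-dimethoxycyclobutane | C=C[C@@H]1CCC1(OC)OC | intermediate
8 | (2E)-but-2-ene-1,4-diol | OC/C=C/CO | starting material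
9 | (2E)-4-{[tert-butyl(diphenyl)silyl]oxy}but-2-en-1-ol | CC(C)(C)[Si](c1ccccc1)(c1ccccc1)OC/C=C/CO | intermediate
10 | [(1R,2R)-2-({[tert-butyl(diphenyl)silyl]oxy}methyl)cyclopropyl]methanol | CC(C)(C)[Si](c1ccccc1)(c1ccccc1)OC[C@@H]1C[C@H]1CO | intermediate
11 | (1R,2R)-2-({[tert-butyl(diphenyl)silyl]oxy}methyl)cyclopropane-1-carbaldehyde | CC(C)(C)[Si](c1ccccc1)(c1ccccc1)OC[C@@H]1C[C@H]1C=O | intermediate
12 | {(E)-[(1R,2R)-2-({[tert-butyl(diphenyl)silyl]oxy}methyl)cyclopropyl]methylidene}[(1S,2S)-2-ethenyl-1-methoxycyclobutyl]oxonium (oxocarbenium ion, O7 cis to vinyl) | C=C[C@@H]1CC[C@]1(OC)/[O+]=C/[C@@H]1C[C@H]1CO[Si](c1ccccc1)(c1ccccc1)C(C)(C)C | intermediate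
13 | (5Z,8R)-8-[(1R,2R)-2-({[tert-butyl(diphenyl)silyl]oxy}methyl)cyclopropyl]-2-methoxy-3,4,7,8-tetrahydrooxocin-1-ium (O-methyl lactonium ion) | COC1=[O+][C@@H]([C@@H]2C[C@H]2CO[Si](c2ccccc2)(c2ccccc2)C(C)(C)C)C/C=C\CC1 | intermediate
14 | (5Z,8R)-8-[(1R,2R)-2-({[tert-butyl(diphenyl)silyl]oxy}methyl)cyclopropyl]-3,4,7,8-tetrahydro-2H-oxocin-2-one | CC(C)(C)[Si](c1ccccc1)(c1ccccc1)OC[C@@H]1C[C@H]1[C@H]1C/C=C\CCC(=O)O1 | intermediate
15 | (8R)-8-[(1R,2R)-2-({[tert-butyl(diphenyl)silyl]oxy}methyl)cyclopropyl]oxocan-2-one | CC(C)(C)[Si](c1ccccc1)(c1ccccc1)OC[C@@H]1C[C@H]1[C@H]1CCCCCC(=O)O1 | intermediate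
16 | (8R)-8-[(1R,2R)-2-(hydroxymethyl)cyclopropyl]oxocan-2-one | OC[C@@H]1C[C@H]1[C@H]1CCCCCC(=O)O1 | intermediate
17 | (1R,2R)-2-[(2R)-8-oxooxocan-2-yl]cyclopropane-1-carbaldehyde | O=C[C@@H]1C[C@H]1[C@H]1CCCCCC(=O)O1 | intermediate
18 | (3Z,6Z)-nona-3,6-dien-1-ol | CC/C=C\C/C=C\CCO | starting material
19 | (3Z,6Z)-nona-3,6-dienal | CC/C=C\C/C=C\CC=O | intermediate
20 | ethynyl(trimethyl)silane | C#C[Si](C)(C)C | starting material
21 | ethyl[(trimethylsilyl)ethynyl]zinc | CC[Zn]C#C[Si](C)(C)C | intermediate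
22 | (3S,5Z,8Z)-1-(trimethylsilyl)undeca-5,8-dien-1-yn-3-ol | CC/C=C\C/C=C\C[C@H](O)C#C[Si](C)(C)C | intermediate
23 | tert-butyl(dimethyl){[(3S,5Z,8Z)-1-(trimethylsilyl)undeca-5,8-dien-1-yn-3-yl]oxy}silane | CC/C=C\C/C=C\C[C@H](O[Si](C)(C)C(C)(C)C)C#C[Si](C)(C)C | intermediate
24 | tert-butyl(dimethyl){[(3S,5Z,8Z)-undeca-5,8-dien-1-yn-3-yl]oxy}silane | CC/C=C\C/C=C\C[C@H](O[Si](C)(C)C(C)(C)C)C#C | intermediate
25 | [(1E,3S,5Z,8Z)-3-{[tert-butyl(dimethyl)silyl]oxy}undeca-1,5,8-trien-1-yl](dicyclohexyl)borane | CC/C=C\C/C=C\C[C@H](O[Si](C)(C)C(C)(C)C)/C=C/B(C1CCCCC1)C1CCCCC1 | intermediate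
26 | [(1E,3S,5Z,8Z)-3-{[tert-butyl(dimethyl)silyl]oxy}undeca-1,5,8-trien-1-yl](ethyl)zinc | CC/C=C\C/C=C\C[C@H](O[Si](C)(C)C(C)(C)C)/C=C/[Zn]CC | intermediate
27 | (8R)-8-[(1R,2R)-2-[(1S,2E,4S,6Z,9Z)-4-{[tert-butyl(dimethyl)silyl]oxy}-1-hydroxydodeca-2,6,9-trien-1-yl]cyclopropyl]oxocan-2-one | CC/C=C\C/C=C\C[C@H](O[Si](C)(C)C(C)(C)C)/C=C/[C@H](O)[C@@H]1C[C@H]1[C@H]1CCCCCC(=O)O1 | intermediate
28 | (8R)-8-[(1R,2R)-2-[(1S,2E,4S,6Z,9Z)-1,4-dihydroxydodeca-2,6,9-trien-1-yl]cyclopropyl]oxocan-2-one | CC/C=C\C/C=C\C[C@H](O)/C=C/[C@H](O)[C@@H]1C[C@H]1[C@H]1CCCCCC(=O)O1 | target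

**Step count and risks**

Total steps: 18. Longest linear sequence: 11 (steps 1–5, 9–12, 17, 18).

Steps most likely to fail:

Step 9 (the proposed new method). Three processes may defeat it: the mixed ketal–oxocarbenium ion may not assemble because transketalisation to the aldehyde acetal wins; the cyclobutyl oxocarbenium ion may lose its allylic α-proton, which erases the C4 configuration that controls C7; or the O-methyl lactonium ion may ionise at the cyclopropylcarbinyl C7–O bond instead of being demethylated. The fallback uses known chemistry, sets out from 11 and returns at 14. Brown allylation of 11 with (+)-Ipc2B(allyl) (Re-face addition, then oxidative work-up) should give (1R)-1-[(1R,2R)-2-({[tert-butyl(diphenyl)silyl]oxy}methyl)cyclopropyl]but-3-en-1-ol F1. Esterification with pent-4-enoic acid (DCC, DMAP) gives the diene ester (1R)-1-[(1R,2R)-2-({[tert-butyl(diphenyl)silyl]oxy}methyl)cyclopropyl]but-3-en-1-yl pent-4-enoate F2. Ring-closing metathesis with the second-generation Grubbs catalyst at high dilution closes the ring at C4=C5 and gives 14, which rejoins the route at step 10.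

Step 17. Facial selectivity at C11 may be poor if the catalyst and the cyclopropane stereocentre are mismatched, and boron-to-zinc exchange may be incomplete. The fallback sets out from 24 (with 17) and returns at 27. Hydrozirconation of 24 with Cp2Zr(H)Cl followed by iodine gives tert-butyl{[(1E,3S,5Z,8Z)-1-iodoundeca-1,5,8-trien-3-yl]oxy}dimethylsilane F3. Nozaki–Hiyama–Kishi coupling of F3 with 17 (CrCl2, NiCl2 cat., DMSO) gives 27 together with its C11 epimer (8R)-8-[(1R,2R)-2-[(1R,2E,4S,6Z,9Z)-4-{[tert-butyl(dimethyl)silyl]oxy}-1-hydroxydodeca-2,6,9-trien-1-yl]cyclopropyl]oxocan-2-one F4. The mixture is oxidised with Dess–Martin periodinane to the enone (8R)-8-[(1R,2R)-2-[(2E,4S,6Z,9Z)-4-{[tert-butyl(dimethyl)silyl]oxy}dodeca-2,6,9-trienoyl]cyclopropyl]oxocan-2-one F5. Corey–Bakshi–Shibata reduction with the oxazaborolidine, in the antipode that leads to (S)-C11, and catecholborane (alkenyl arm taken as the large group) should then return 27 as one epimer.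

Step 14. The β,γ-unsaturated aldehyde may isomerise into conjugation during the slow catalytic addition, and an unbranched aldehyde may give a low enantiomeric ratio. The fallback sets out from 20 and returns at 23; it sets C14 on a robust ynal and forms C16=C17 last. Deprotonation of 20 (n-BuLi) and formylation with DMF gives 3-(trimethylsilyl)prop-2-ynal F6. Brown allylation with (−)-Ipc2B(allyl) (Si face) should give (3S)-1-(trimethylsilyl)hex-5-en-1-yn-3-ol F7. Silylation (TBSCl, imidazole) gives tert-butyl(dimethyl){[(3S)-1-(trimethylsilyl)hex-5-en-1-yn-3-yl]oxy}silane F8. Ozonolysis of the terminal alkene (O3, −78 °C; PPh3) gives (3S)-3-{[tert-butyl(dimethyl)silyl]oxy}-5-(trimethylsilyl)pent-4-ynal F9. A Z-selective Wittig reaction of F9 with the ylide from [(3Z)-hex-3-en-1-yl](triphenyl)phosphonium bromide F10 (made from commercial (3Z)-1-bromohex-3-ene and PPh3; NaN(SiMe3)2, THF, −78 °C) gives 23.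

Further compounds

F1 | step 9 | (1R)-1-[(1R,2R)-2-({[tert-butyl(diphenyl)silyl]oxy}methyl)cyclopropyl]but-3-en-1-ol | CC(C)(C)[Si](c1ccccc1)(c1ccccc1)OC[C@@H]1C[C@H]1[C@H](O)CC=C
F2 | step 9 | (1R)-1-[(1R,2R)-2-({[tert-butyl(diphenyl)silyl]oxy}methyl)cyclopropyl]but-3-en-1-yl pent-4-enoate | CC(C)(C)[Si](c1ccccc1)(c1ccccc1)OC[C@@H]1C[C@H]1[C@H](OC(=O)CCC=C)CC=C
F3 | step 17 | tert-butyl{[(1E,3S,5Z,8Z)-1-iodoundeca-1,5,8-trien-3-yl]oxy}dimethylsilane | CC/C=C\C/C=C\C[C@H](O[Si](C)(C)C(C)(C)C)/C=C/I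
F4 | step 17 | (8R)-8-[(1R,2R)-2-[(1R,2E,4S,6Z,9Z)-4-{[tert-butyl(dimethyl)silyl]oxy}-1-hydroxydodeca-2,6,9-trien-1-yl]cyclopropyl]oxocan-2-one | CC/C=C\C/C=C\C[C@H](O[Si](C)(C)C(C)(C)C)/C=C/[C@@H](O)[C@@H]1C[C@H]1[C@H]1CCCCCC(=O)O1
F5 | step 17 | (8R)-8-[(1R,2R)-2-[(2E,4S,6Z,9Z)-4-{[tert-butyl(dimethyl)silyl]oxy}dodeca-2,6,9-trienoyl]cyclopropyl]oxocan-2-one | CC/C=C\C/C=C\C[C@H](O[Si](C)(C)C(C)(C)C)/C=C/C(=O)[C@@H]1C[C@H]1[C@H]1CCCCCC(=O)O1
F6 | step 14 | 3-(trimethylsilyl)prop-2-ynal | C[Si](C)(C)C#CC=O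
F7 | step 14 | (3S)-1-(trimethylsilyl)hex-5-en-1-yn-3-ol | C=CC[C@H](O)C#C[Si](C)(C)C
F8 | step 14 | tert-butyl(dimethyl){[(3S)-1-(trimethylsilyl)hex-5-en-1-yn-3-yl]oxy}silane | C=CC[C@H](O[Si](C)(C)C(C)(C)C)C#C[Si](C)(C)C
F9 | step 14 | (3S)-3-{[tert-butyl(dimethyl)silyl]oxy}-5-(trimethylsilyl)pent-4-ynal | O=CC[C@H](O[Si](C)(C)C(C)(C)C)C#C[Si](C)(C)C
F10 | step 14 | [(3Z)-hex-3-en-1-yl](triphenyl)phosphonium bromide | CC/C=C\CC[P+](c1ccccc1)(c1ccccc1)c1ccccc1.[Br-]
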